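**Retrosynthetic overview**
1. The two esters (angelate on O2, 4-hydroxybenzoate on O6) go on last; the C6 carbinol comes from a C6 ketone, so the core is 2β,4β-dihydroxydauc-8-en-6-one, a trans-fused hydroazulenone.
2. Key disconnection is the ring-fusion bond C1–C5: the hydroazulenone comes from a cis-decalin (bicyclo[4.4.0]) 4β,5β-epoxy-2β,6β-diol. An epoxy-alcohol semipinacol shifts C1 from C6 to C5, which contracts cyclohexane ring A to the cyclopentane and enlarges cyclohexene ring B to the cycloheptenone in one operation.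
3. Enabling feature: the 1,3-dioxygenation C4(OH)–C5(H)–C6(O) that straddles fusion carbon C5, with the tertiary C4–OH (five-membered ring) cis to the C5–C6 bond (seven-membered ring) and C6 next to quaternary C1. This is the β-hydroxy ketone left by a 2,3-epoxy alcohol whose carbinol carbon carries the migrating group.
4. The decalin comes from ring B closure by RCM (C8=C9) after methallyl addition to the C6 carbonyl of a 6,6-disubstituted cyclohexenone; the epoxide comes from hydroxyl-directed epoxidation.
5. Ring A is the p-menthane ring of (R)-carvone (epoxidation and reductive allylation give C2–O and quaternary C1). Ring order: A (chiral pool), then B (RCM), then the 5/7 pair (key step).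

Key step: step 10

Remark: C1–C10 are the daucane locants of the target (C1 = C–CH3 quaternary, C2 = CH–O, C4 = C(OH)iPr, C5 = fusion CH, C6 = aroyloxy carbon, C8 = alkene C–CH3). They coincide with bicyclo[4.4.0]decane locants and are kept for all bicyclic precursors; β is the face of the C1 methyl. Compounds 9, 15 and 19 are assumed to be purchased.

**Route**

Step 1
Reactants: 1 (R)-(−)-carvone, (5R)-2-methyl-5-(prop-1-en-2-yl)cyclohex-2-en-1-one
Product: 2 (R)-carvotanacetone, (5R)-2-methyl-5-(propan-2-yl)cyclohex-2-en-1-one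
Conditions: H2 (1 atm), RhCl(PPh3)3 (cat.), toluene/EtOH, rt
Reagents that add atoms: none
Why: Homogeneous hydrogenation with Wilkinson's catalyst should reduce only the unhindered 1,1-disubstituted isopropenyl alkene and leave the trisubstituted conjugated enone and the existing stereocentre untouched.

Step 2
Reactants: 2 (R)-carvotanacetone
Product: 3 (1R,4R,6R)-1-methyl-4-(propan-2-yl)-7-oxabicyclo[4.1.0]heptan-2-one (epoxide trans to isopropyl)
Conditions: 30% H2O2, NaOH (cat.), MeOH, 0 °C
Reagents that add atoms: hydrogen peroxide, OO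
Why: Weitz–Scheffer nucleophilic epoxidation, in which hydroperoxide adds axially to the enone β-carbon (future C2) anti to the isopropyl group, so the C2–O bond is set trans to isopropyl.

Step 3
Reactants: 3 epoxy ketone; 4 allyl bromide (3-bromoprop-1-ene)
Product: 6 (2S,3R,5R)-3-hydroxy-2-methyl-5-(propan-2-yl)-2-(prop-2-en-1-yl)cyclohexan-1-one (OH cis to the methyl; trans to allyl and isopropyl), via dilithium enolate-alkoxide 5 (not isolated)
Conditions: Li (2.2 equiv), NH3(l)/THF, −78 °C; then 4 (1.5 equiv), −78 → −33 °C; solid NH4Cl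
Reagents that add atoms: allyl bromide (4), C=CCBr
Why: Dissolving-metal reductive cleavage of the Cα–O bond of the α,β-epoxy ketone gives the regiodefined enolate/β-alkoxide, which is C-allylated in situ (reductive alkylation); the allyl group should enter axially and anti to the pseudoaxial β-OLi group, making C1 quaternary with its methyl cis to the C2 oxygen.

Step 4
Reactants: 6 hydroxy ketone
Product: 7 (2S,3R,5R)-3-[(tert-butyldimethylsilyl)oxy]-2-methyl-5-(propan-2-yl)-2-(prop-2-en-1-yl)cyclohexan-1-one
Conditions: TBSOTf (1.2 equiv), 2,6-lutidine, CH2Cl2, −78 → 0 °C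
Reagents that add atoms: tert-butyldimethylsilyl trifluoromethanesulfonate, CC(C)(C)[Si](C)(C)OS(=O)(=O)C(F)(F)F
Why: Silyl triflate silylation of the hindered secondary alcohol protects it against the oxidant of step 5 and supplies the bulky β substituent that steers step 6.

Step 5
Reactants: 7 silyloxy ketone
Product: 8 (5R,6S)-5-[(tert-butyldimethylsilyl)oxy]-6-methyl-3-(propan-2-yl)-6-(prop-2-en-1-yl)cyclohex-2-en-1-one
Conditions: IBX (2.5 equiv), DMSO/fluorobenzene 1:2, 70 °C
Reagents that add atoms: none
Why: IBX dehydrogenation of the ketone can only go towards C5 because C1 is quaternary, so the C4=C5 enone should form regiospecifically and the now unneeded C4 stereocentre is erased.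

Step 6
Reactants: 8 enone; 9 (2-methylprop-2-en-1-yl)magnesium chloride
Product: 10 (1S,5R,6S)-5-[(tert-butyldimethylsilyl)oxy]-6-methyl-1-(2-methylprop-2-en-1-yl)-3-(propan-2-yl)-6-(prop-2-en-1-yl)cyclohex-2-en-1-ol (methallyl cis to allyl; OH, CH3 and OTBS on the other face)
Conditions: 9 (0.5 M in THF, 1.5 equiv), THF, −78 °C; aq. NH4Cl
Reagents that add atoms: 2-methylallylmagnesium chloride (9), C=C(C)C[Mg]Cl
Why: Grignard 1,2-addition of an allylic reagent to the enone carbonyl; in the half-chair with OTBS equatorial, attack should be axial and anti to the pseudoaxial C1 methyl (the other conformer is blocked on both faces by axial allyl and syn-axial OTBS), so C6 gets its hydroxyl β and the methallyl group cis to allyl.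

Step 7
Reactants: 10 triene alcohol
Product: 11 cis-fused (1S,2R,6S)-2-[(tert-butyldimethylsilyl)oxy]-1,8-dimethyl-4-(propan-2-yl)bicyclo[4.4.0]deca-4,8-dien-6-ol (1-CH3, 2-OTBS and 6-OH all β)
Conditions: Grubbs second-generation catalyst (5 mol %), CH2Cl2 (5 mM), 40 °C
Reagents that add atoms: none
Why: Ring-closing metathesis of the monosubstituted with the 1,1-disubstituted alkene should close cyclohexene ring B with the trisubstituted C8=C9 alkene; the cis ring fusion follows from step 6 and the ring C4=C5 alkene is inert.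

Step 8
Reactants: 11 silyl ether
Product: 12 cis-fused (1S,2R,6S)-1,8-dimethyl-4-(propan-2-yl)bicyclo[4.4.0]deca-4,8-diene-2,6-diol (both OH β)
Conditions: TBAF (1 M in THF), THF, 0 °C → rt; aq. work-up
Reagents that add atoms: none
Why: Fluoride cleavage of the silyl ether frees the 2β-hydroxyl, which is wanted as a second ligand on the β face in steps 9 and 10 and as the later acylation site.

Step 9
Reactants: 12 diene diol
Product: 13 (1S,2R,4R,5R,6R)-4,5-epoxy-1,8-dimethyl-4-(propan-2-yl)bicyclo[4.4.0]dec-8-ene-2,6-diol (4β,5β-epoxide, cis to both hydroxyls and to the C1 methyl)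
Conditions: VO(acac)2 (5 mol %), t-BuOOH (decane solution, 1.3 equiv), CH2Cl2, 0 °C
Reagents that add atoms: tert-butyl hydroperoxide, CC(C)(C)OO
Why: Vanadium-catalysed hydroxyl-directed epoxidation should select the allylic C4=C5 alkene over the homoallylic C8=C9 alkene and deliver oxygen syn to the 6β-OH (and the homoallylic 2β-OH) on the convex β face, setting C4 and C5.

Step 10
Reactants: 13 epoxy diol
Product: 14 2β,4β-dihydroxydauc-8-en-6-one (trans-fused hydroazulenone; 1β-CH3, 5α-H)
Conditions: ZnBr2 (1.0 equiv), CH2Cl2, −20 → 0 °C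
Reagents that add atoms: none
Why: Zn(II) is held by the 2β- and 6β-hydroxyls and activates the cis (4β,5β) epoxide oxygen; as the C5–O bond lengthens, the ring-fusion σ-bond C6–C1 shifts to C5 from the face opposite the oxygen while the C6–O lone pair closes to the ketone, i.e. a type-3 semipinacol (epoxy-alcohol pinacol-type) rearrangement. The closest known reaction types are the Lewis-acid rearrangement of tertiary 2,3-epoxy alcohols to β-hydroxy ketones and the pinacol-type ring contraction/ring expansion of decalin hydroxy sulfonates to hydroazulenones. The cyclopentane (C1–C2–C3–C4–C5) is closed by this suprafacial 1,2-alkyl shift as a ring contraction of ring A (a 3-exo-tet attack of the C6–C1 bond on C5), and the same shift closes the seven-membered ring (C1, C5, C6, C7, C8, C9, C10) by one-carbon enlargement of ring B. C5 is the only new stereocentre and is set by inversion at the epoxide carbon (H5 ends α, trans to the C1 methyl, giving the trans fusion); C1 migrates with retention and C4 keeps its oxygen as the 4β tertiary alcohol cis to C6, all relayed from the epoxide face dictated by the 6β-OH. Two selectivities are needed: cleavage of C5–O instead of the tertiary C4–O bond, which rests only on the push of the zinc-bound C6 oxygen and the participation of the electron-rich quaternary C1 (both available to C5 alone), and migration of C1 instead of C7, which rests on the 1,3-diaxial O2–Zn–O6 chelate that fixes ring A in the half-chair where C7 is equatorial and only the endocyclic C6–C1 bond can become antiperiplanar to C5–O (towards the boat) without the ring flip that would break the chelate.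

Step 11
Reactants: 14 dihydroxy ketone; 15 angelic acid, (Z)-2-methylbut-2-enoic acid
Product: 17 2β-angeloyloxy-4β-hydroxydauc-8-en-6-one, via mixed anhydride 16 (not isolated)
Conditions: 15, 2,4,6-trichlorobenzoyl chloride, Et3N, toluene, rt; then 14, 80 °C
Reagents that add atoms: angelic acid (15), C/C=C(/C)C(=O)O
Why: Yamaguchi-type esterification through the preformed mixed anhydride without a nucleophilic catalyst should keep the Z geometry, and only the secondary 2β-hydroxyl reacts because the 4β-hydroxyl is tertiary.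

Step 12
Reactants: 17 keto angelate
Product: 18 2β-angeloyloxydauc-8-ene-4β,6α-diol
Conditions: Me4NBH(OAc)3 (5 equiv), MeCN/AcOH 1:1, −20 °C → rt
Reagents that add atoms: none
Why: Hydroxyl-directed Evans–Saksena reduction, in which the acetoxyborohydride bound to the 4β-oxygen delivers hydride intramolecularly to the β face of the C6 carbonyl, should give the 6α-alcohol, the epimer that external hydride (attack anti to the C1 methyl) would not give.

Step 13
Reactants: 18 diol angelate; 19 4-[(tert-butyldimethylsilyl)oxy]benzoic acid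
Product: 20 2β-angeloyloxy-6α-{4-[(tert-butyldimethylsilyl)oxy]benzoyloxy}dauc-8-en-4β-ol
Conditions: 19, DCC, DMAP (cat.), CH2Cl2, rt
Reagents that add atoms: 4-[(tert-butyldimethylsilyl)oxy]benzoic acid (19), CC(C)(C)[Si](C)(C)Oc1ccc(cc1)C(=O)O
Why: Steglich esterification should acylate the only secondary hydroxyl (6α) while the tertiary 4β-hydroxyl stays free, and the silyl ether keeps the phenol from self-acylation.

Step 14
Reactants: 20 silyl-protected diester
Product: 21 target, 2β-angeloyloxy-6α-(4-hydroxybenzoyloxy)dauc-8-en-4β-ol (CNP0188626.1)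
Conditions: TBAF (1.05 equiv), AcOH (1.1 equiv), THF, 0 °C
Reagents that add atoms: none
Why: Buffered fluoride cleaves the aryl silyl ether rapidly, and under these mild conditions both esters, the angelate geometry and the tertiary alcohol should survive.

**Compound list**
1 | (R)-(−)-carvone | CC1=CC[C@@H](C(C)=C)CC1=O | starting material
2 | (R)-carvotanacetone | CC1=CC[C@@H](C(C)C)CC1=O | intermediate
3 | (1R,4R,6R)-1-methyl-4-(propan-2-yl)-7-oxabicyclo[4.1.0]heptan-2-one | O=C1C[C@H](C(C)C)C[C@H]2O[C@@]12C | intermediate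
4 | allyl bromide | C=CCBr | starting material
5 | dilithium (3R,5R)-2-methyl-5-(propan-2-yl)cyclohex-1-ene-1,3-diolate | [Li]OC1=C(C)[C@H](O[Li])C[C@@H](C(C)C)C1 | intermediate
6 | (2S,3R,5R)-3-hydroxy-2-methyl-5-(propan-2-yl)-2-(prop-2-en-1-yl)cyclohexan-1-one | O=C1C[C@H](C(C)C)C[C@@H](O)[C@]1(C)CC=C | intermediate
7 | (2S,3R,5R)-3-[(tert-butyldimethylsilyl)oxy]-2-methyl-5-(propan-2-yl)-2-(prop-2-en-1-yl)cyclohexan-1-one | O=C1C[C@H](C(C)C)C[C@@H](O[Si](C)(C)C(C)(C)C)[C@]1(C)CC=C | intermediate
8 | (5R,6S)-5-[(tert-butyldimethylsilyl)oxy]-6-methyl-3-(propan-2-yl)-6-(prop-2-en-1-yl)cyclohex-2-en-1-one | C=CC[C@]1(C)C(=O)C=C(C(C)C)C[C@H]1O[Si](C)(C)C(C)(C)C | intermediate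
9 | (2-methylprop-2-en-1-yl)magnesium chloride | C=C(C)C[Mg]Cl | starting material
10 | (1S,5R,6S)-5-[(tert-butyldimethylsilyl)oxy]-6-methyl-1-(2-methylprop-2-en-1-yl)-3-(propan-2-yl)-6-(prop-2-en-1-yl)cyclohex-2-en-1-ol | C=CC[C@]1(C)[C@](O)(CC(C)=C)C=C(C(C)C)C[C@H]1O[Si](C)(C)C(C)(C)C | intermediate
11 | cis-fused (1S,2R,6S)-2-[(tert-butyldimethylsilyl)oxy]-1,8-dimethyl-4-(propan-2-yl)bicyclo[4.4.0]deca-4,8-dien-6-ol | CC1=CC[C@@]2(C)[C@H](O[Si](C)(C)C(C)(C)C)CC(C(C)C)=C[C@@]2(O)C1 | intermediate
12 | cis-fused (1S,2R,6S)-1,8-dimethyl-4-(propan-2-yl)bicyclo[4.4.0]deca-4,8-diene-2,6-diol | CC1=CC[C@@]2(C)[C@H](O)CC(C(C)C)=C[C@@]2(O)C1 | intermediate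
13 | (1S,2R,4R,5R,6R)-4,5-epoxy-1,8-dimethyl-4-(propan-2-yl)bicyclo[4.4.0]dec-8-ene-2,6-diol | CC1=CC[C@@]2(C)[C@H](O)C[C@]3(C(C)C)O[C@@H]3[C@@]2(O)C1 | intermediate
14 | 2β,4β-dihydroxydauc-8-en-6-one | O[C@@H]1C[C@@](O)(C(C)C)[C@@H]2C(=O)CC(C)=CC[C@]21C | intermediate
15 | angelic acid | C/C=C(/C)C(=O)O | starting material
16 | angelic 2,4,6-trichlorobenzoic anhydride | C/C=C(/C)C(=O)OC(=O)c1c(Cl)cc(Cl)cc1Cl | intermediate
17 | 2β-angeloyloxy-4β-hydroxydauc-8-en-6-one | C/C=C(/C)C(=O)O[C@@H]1C[C@@](O)(C(C)C)[C@@H]2C(=O)CC(C)=CC[C@]21C | intermediate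
18 | 2β-angeloyloxydauc-8-ene-4β,6α-diol | C/C=C(/C)C(=O)O[C@@H]1C[C@@](O)(C(C)C)[C@@H]2[C@@H](O)CC(C)=CC[C@]21C | intermediate
19 | 4-[(tert-butyldimethylsilyl)oxy]benzoic acid | CC(C)(C)[Si](C)(C)Oc1ccc(cc1)C(=O)O | starting material
20 | 2β-angeloyloxy-6α-{4-[(tert-butyldimethylsilyl)oxy]benzoyloxy}dauc-8-en-4β-ol | C/C=C(/C)C(=O)O[C@@H]1C[C@@](O)(C(C)C)[C@@H]2[C@@H](OC(=O)c3ccc(O[Si](C)(C)C(C)(C)C)cc3)CC(C)=CC[C@]21C | intermediate
21 | 2β-angeloyloxy-6α-(4-hydroxybenzoyloxy)dauc-8-en-4β-ol (CNP0188626.1) | C/C=C(/C)C(=O)O[C@@H]1C[C@@](O)(C(C)C)[C@@H]2[C@@H](OC(=O)c3ccc(O)cc3)CC(C)=CC[C@]21C | target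

**Step count and risks**
Total: 14 steps. Longest linear sequence: 14 steps (1 → 21).

Step 10 (key step). What may go wrong is ionisation of the tertiary C4–O bond instead of C5–O (then hydride shift or elimination), or migration of C7 instead of C1. The fallback replaces the epoxide by a sulfonate, so that only C5 carries a leaving group and the classical equatorial-sulfonate rule governs the shift. It sets out from 11. Hydrogen-bond-directed dihydroxylation with OsO4/TMEDA (CH2Cl2, −78 °C, then reductive work-up) should oxidise the allylic C4=C5 alkene syn to the 6β-OH and give the all-β 2-[(tert-butyldimethylsilyl)oxy]-1,8-dimethyl-4-(propan-2-yl)bicyclo[4.4.0]dec-8-ene-4,5,6-triol F1. MsCl/Et3N at −20 °C should sulfonylate only the secondary C5 hydroxyl to give the C5 methanesulfonate F2. In the chair with isopropyl equatorial, this mesylate is equatorial and antiperiplanar to the C6–C1 ring-fusion bond, and it cannot be displaced to an epoxide by the cis hydroxyls. Et3Al in CH2Cl2 (−78 → 0 °C) should then induce the pinacol-type shift of the quaternary C1 to give 2β-[(tert-butyldimethylsilyl)oxy]-4β-hydroxydauc-8-en-6-one F3. TBAF removes the silyl ether and the route is rejoined at 14.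

Step 3. What may go wrong is retro-aldol cleavage of the lithium aldolate, O-allylation, or poor facial selectivity in the enolate alkylation. The fallback uses silicon as a masked hydroxyl and sets out from 2. Conjugate addition of lithium bis[dimethyl(phenyl)silyl]cuprate (THF, −78 °C), anti to isopropyl, followed by trapping of the enolate with allyl bromide anti to the silyl group, should give the 3-[dimethyl(phenyl)silyl] analogue of 6 (silyl in place of hydroxyl, same configuration) F4. Fleming–Tamao oxidation (HBF4·OEt2, CH2Cl2; then H2O2, KF, KHCO3, THF/MeOH) proceeds with retention and rejoins the route at 6.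

Step 12. What may go wrong is slow ligand exchange at the tertiary 4β-hydroxyl, so that undirected hydride attacks anti to the C1 methyl and the wrong C6 epimer forms. The fallback sets out from 17 and makes that epimer on purpose. Luche reduction (NaBH4, CeCl3, MeOH, −40 °C) should give 2β-angeloyloxydauc-8-ene-4β,6β-diol F5. Mitsunobu esterification of F5 with acid 19 (PPh3, DIAD, toluene) inverts C6 and delivers the aroyl ester directly, rejoining the route at 20.

Further compounds
F1 | step 10 | all-β 2-[(tert-butyldimethylsilyl)oxy]-1,8-dimethyl-4-(propan-2-yl)bicyclo[4.4.0]dec-8-ene-4,5,6-triol | CC1=CC[C@@]2(C)[C@H](O[Si](C)(C)C(C)(C)C)C[C@@](O)(C(C)C)[C@H](O)[C@@]2(O)C1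
F2 | step 10 | C5 methanesulfonate of F1 | CC1=CC[C@@]2(C)[C@H](O[Si](C)(C)C(C)(C)C)C[C@@](O)(C(C)C)[C@H](OS(C)(=O)=O)[C@@]2(O)C1
F3 | step 10 | 2β-[(tert-butyldimethylsilyl)oxy]-4β-hydroxydauc-8-en-6-one | CC(C)(C)[Si](C)(C)O[C@@H]1C[C@@](O)(C(C)C)[C@@H]2C(=O)CC(C)=CC[C@]21C
F4 | step 3 | 3-[dimethyl(phenyl)silyl]-2-methyl-5-(propan-2-yl)-2-(prop-2-en-1-yl)cyclohexan-1-one (silyl cis to methyl, trans to allyl and isopropyl) | O=C1C[C@H](C(C)C)C[C@@H]([Si](C)(C)c2ccccc2)[C@]1(C)CC=C
F5 | step 12 | 2β-angeloyloxydauc-8-ene-4β,6β-diol | C/C=C(/C)C(=O)O[C@@H]1C[C@@](O)(C(C)C)[C@@H]2[C@H](O)CC(C)=CC[C@]21C
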